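## The problem

The target is a germacranolide (numbering: ring carbons C1–C10, lactone carbons C11–C13, C14 on C10, C15 on C4). Its ten-membered carbocycle is bridged by an oxygen between C3 and C10, so C3 is a hemiketal carbon inside an 11-oxabicyclo[6.2.1]undecene. The ring carries a cis-fused α-methylene-γ-butyrolactone on C6–C7, an (R)-2-methylbutanoate on C8, a Z C4=C5 alkene and a free primary alcohol at C14.

A synthesis must make a medium ring, which direct cyclisation does poorly, and place five stereocenters on it: the contiguous C6, C7, C8 (all three hydrogens on one face), the quaternary carbinol C10 and the hemiketal C3. C3 needs no control of its own, because the oxygen bridge can span only one face once C10 is fixed. C6 and C7 can be set together as a cis 1,2-pair. C8 lies next to C7 but in a flexible ring, and C10 is remote from the C6–C8 triad, so both call for reagent control.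

Several groups will not survive rough treatment:
- the exo-methylene lactone (a Michael acceptor);
- the allylic hemiketal, which is the ring tautomer of a Z-enone with a γ-acyloxy group;
- the epimerisable α-carbon of the ester;
- the C8 acyloxy group, cis to the lactone carbonyl and so open to translactonisation under base;
- at the ketone stage, a C8 carbonyl β to the lactone oxygen on C6 (elimination, C7 epimerisation).

The enabling feature is that C3 and C8 are both oxidised and lie 1,6 to each other, with four carbons on either side. The ring is therefore the perimeter of two six-membered rings, ring A (C3–C4–C5–C6–C7–C8) and ring B (C3–C2–C1–C10–C9–C8), whose shared C3=C8 double bond has been cleaved. Ring B of that octalin can be a benzene ring, so the medium ring can be drawn from a tetralin.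

## Retrosynthesis

**33 ⇒ 32 ⇒ 30.** No skeletal bond is cut. The C14 silyl ether of 32 is removed last, and the C4=C5 alkene is taken back to the saturated hemiketal 30. Because 30 is the ring tautomer of a C3 ketone, C4 can be functionalised through the enol and the alkene made by syn-elimination. Introducing the alkene earlier is excluded, since an alkene in ring A would not survive the oxidative cleavage. The forward step must enolise toward C4 rather than C2 and eliminate into the ring rather than toward C15; the bridged hemiketal admits only the Z alkene.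

**30 ⇒ 29 ⇒ 26.** The C11=C13 bond is cut back to the lactone methylene (Mannich methylenation), and the hemiketal to the methyl ketal. Methylenation is placed before the dehydrogenation and on the ketal: strong base on the free hemiketal or on its enone tautomer would be destructive, whereas 26 has no acidic hydroxyl and only the lactone α-methylene is easily deprotonated.

**26 ⇒ 24 + 25 ⇒ 23.** The ester C–O bond is cut to alcohol 24 and acid 25, and the C8–H bond to ketone 23. The forward reduction must give 8R under non-basic conditions, because the C8 ketone is β to the lactone oxygen.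

**23 ⇒ 21.** The C3–O10 and C3–OMe bonds are cut, returning the 3,8-diketone 21. This ketalisation is what tells the two carbonyls apart: O10 is 1,4 to C3 (five-membered ring) but 1,3 to C8 (no ring possible). A C10/C14 acetonide was rejected because its removal frees O14 as well, and O14 can reach C8 through a five-membered hemiketal. O10 and O14 are therefore protected separately in 21 (trimethylsilyl and tert-butyldiphenylsilyl).

**21 ⇒ 19 (key).** C3 and C8 are reconnected as the tetrasubstituted ring-fusion alkene of octalin 19. The precursor has two six-membered rings instead of a ten-membered one and a single alkene, so the forward ozonolysis needs no selectivity. This is preferred to any ring closure because the medium ring is already present as the perimeter of the bicycle.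

**19 ⇒ 18 ⇒ 16 ⇒ 15 ⇒ 14 ⇒ 13.** The C10–O bond is traced to an epoxide across C1=C10, opened by hydride at C1, and the epoxide to the allylic alcohol 13. C10 is thus set by a catalyst through the C14 hydroxyl, independent of the distant C6/C7 pair. The lactone is reduced along with the epoxide (16) and restored by oxidative lactonisation (18), which costs one step but avoids any protecting group on O6.

**13 ⇒ 10.** The two isolated alkenes of 13 (C3=C8 and C1=C10) are returned to the benzene ring of tetralin 10. The forward Birch reduction must protonate the two unsubstituted para carbons C2 and C9, which is the normal course for a 1,2,4-trialkylbenzene.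

**10 ⇒ 9.** The C10–C14 bond is cut to aryl bromide 9. A cross-coupling that delivers the hydroxymethyl group directly is preferred to carbonylation followed by reduction, which would also reduce the lactone.

**9 ⇒ 7.** The C6–H bond and the lactone C–O bond are cut to γ-keto ester 7. C7 is benzylic and α to the ketone, so it epimerises freely and one asymmetric reduction can set C6 and C7 together as the cis pair.

**7 ⇒ 4 + 5 and 4 ⇒ 1 + 2.** The C7–C11 bond is cut (enamine alkylation of 2-tetralone 4 with 5). Then C5–C6 and C3–C4 are cut (acylation of propene 2 by the acid chloride of 1 and ring closure of the resulting cation), reaching three commercial compounds.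

## Roads not taken

**Alternative 1:** The cut is the C3–O10 bond together with the C3/C6 oxidation state, traced to a furan whose ring carbons are C3–C6; the ten-membered ring is left open at C7–C8. In the forward key step, anodic oxidation of the furan precursor of A1 in methanol gives a radical cation. The tethered C10 hydroxyl adds at C3 and the solvent at C6, giving the methoxy dioxaspirononene A1.
- Merits: the Z geometry of C4=C5 is guaranteed because the alkene is formed inside a five-membered ring. C3 and C6 arrive at the right oxidation level without any enolisation chemistry, and no chemical oxidant is needed.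
- Weak points: A1 still lacks the carbocycle. It must be closed at C7–C8 by an aldol reaction of an unmasked Z-ene-dione, a system prone to isomerisation and to reversion to the furan. C6, C7 and C8 are all created late on a flexible ring.
- Comparison: for the alkene and the hemiketal this road is better than the chosen plan, whose weakest step is the late dehydrogenation. The chosen plan sets against it a ring formation that cannot fail and a C6/C7 pair made on a rigid six-membered ring.

**Alternative 2:** The cuts are C1–C2 and C3–O10. In the forward key step, the C2 carbanion of the epoxy keto sulfone precursor of A2 opens the C1–C10 epoxide at C1, and the liberated C10 alkoxide adds to the C3 ketone, giving the sulfonyl hemiketal A2.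
- Merits: the precursor is open-chain and already carries C6, C7, C8, the ester and a Z alkene made by olefination. Ring and bridge form in one step, and only desulfonylation, methylenation and desilylation remain.
- Weak points: closing a ten-membered ring by alkylating a doubly stabilised carbanion with an epoxide is slow and competes with O-alkylation and oligomerisation. The base acts on a Z-enone with an acyloxy group at the γ carbon and on the C8 ester. Reductive desulfonylation next to the enone/hemiketal system is delicate.
- Comparison: the endgame is shorter than in the chosen plan and has no dehydrogenation. The chosen plan offers instead a ring-forming event with close precedent and no dependence on medium-ring cyclisation kinetics.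

**Alternative 3:** The cut is C7–C8, with O8 reconnected to C13 in a thirteen-membered allyl ether. In the forward key step, tin–lithium exchange at C8 of the stannyl ether precursor of A3 triggers a [2,3]-Wittig–Still shift. This forms C7–C8, breaks O8–C13, contracts the ring to ten members and creates the C11=C13 methylene, giving the homoallylic alcohol A3.
- Merits: C7 and C8 are formed in one concerted, ordered step, the exo-methylene arises without enolate chemistry, and the C3 methyl ketal and Z alkene are already in place.
- Weak points: the thirteen-membered α-stannyl ether needs its own macrocyclisation and an enantioenriched stannane. A [1,2]-shift can compete, and facial selectivity in a transannular transition state is hard to predict. A3 carries three identical silyl ethers to be told apart, and C12 must still be oxidised and lactonised.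
- Comparison: this road is better at building the methylene lactone framework and the C7/C8 pair. The chosen plan answers with cheap aromatic starting materials, catalyst-controlled stereocenters and a shorter overall sequence.

Key step: step 11

Assumption 1: C4 is formed racemic in step 1 and both configurations are carried forward, since C4 becomes trigonal in step 17; the SMILES of 4–31 leave C4 undefined.
Assumption 2: the (S,S)-TsDPEN ruthenium catalyst is taken to reduce the 2-tetralone carbonyl with the same spatial sense as it reduces aryl ketones (6S); if the sense proves opposite, the (R,R) catalyst is used.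
Assumption 3: locants in names follow germacrane numbering unless a systematic name is given; the configuration of every compound is the one in its SMILES.

## Route

Step 1
Reactants: 1 (3-bromophenyl)acetic acid; 2 propene
Product: 4 7-bromo-4-methyl-3,4-dihydronaphthalen-2(1H)-one (racemic), via (3-bromophenyl)acetyl chloride 3 (not isolated)
Conditions: (COCl)2, cat. DMF, CH2Cl2, rt; then AlCl3, propene, CH2Cl2, −10 → 0 °C
Reagents that add atoms: none
Why: Friedel–Crafts acylation of the alkene (acyl group to the CH2 terminus) followed by cycloalkylation of the secondary cation onto the ring, the known 2-tetralone synthesis from arylacetyl chlorides and alkenes; closure para to bromine (less hindered, resonance-activated) should place Br at C7 of the tetralone, which is C10 of the target.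

Step 2
Reactants: 4 7-bromo-4-methyl-3,4-dihydronaphthalen-2(1H)-one; 5 ethyl bromoacetate
Product: 7 ethyl 2-(7-bromo-4-methyl-2-oxo-1,2,3,4-tetrahydronaphthalen-1-yl)acetate (isomer mixture), via pyrrolidine enamine 6 (not isolated)
Conditions: pyrrolidine, cat. TsOH, toluene, reflux (−H2O); then 5, MeCN, reflux; then aq. NaOAc–AcOH, rt
Reagents that add atoms: none
Why: Stork enamine alkylation; 2-tetralones give the styrene-conjugated C1=C2 enamine, which is C-alkylated once at the benzylic carbon by the reactive α-halo ester; the configuration at this carbon is left open because it is labile.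

Step 3
Reactants: 7 ethyl 2-(7-bromo-4-methyl-2-oxo-1,2,3,4-tetrahydronaphthalen-1-yl)acetate
Product: 9 (3aS,9bR)-8-bromo-5-methyl-3a,4,5,9b-tetrahydronaphtho[2,1-b]furan-2(1H)-one (cis-fused), via cis hydroxy ester 8 (not isolated)
Conditions: RuCl[(S,S)-TsDPEN](p-cymene) (1 mol%), HCO2H–Et3N (5:2), DMF, 40 °C; then cat. TsOH, toluene, 60 °C
Reagents that add atoms: none
Why: Noyori–Ikariya asymmetric transfer hydrogenation under dynamic kinetic resolution: the benzylic α-carbon (C7) epimerises quickly under Et3N and hydride is delivered anti to its substituent, so the catalyst sets C6 and the resolution sets C7 as the cis pair; acid then closes the cis γ-hydroxy ester to the lactone.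

Step 4
Reactants: 9 (3aS,9bR)-8-bromo-5-methyl-3a,4,5,9b-tetrahydronaphtho[2,1-b]furan-2(1H)-one
Product: 10 (3aS,9bR)-8-(hydroxymethyl)-5-methyl-3a,4,5,9b-tetrahydronaphtho[2,1-b]furan-2(1H)-one
Conditions: Bu3SnCH2OH, Pd(PPh3)4 (5 mol%), 1,4-dioxane, 100 °C
Reagents that add atoms: (tributylstannyl)methanol, OC[Sn](CCCC)(CCCC)CCCC
Why: Stille coupling of an aryl bromide with (tributylstannyl)methanol transfers the hydroxymethyl group under neutral conditions, so the lactone is untouched and C14 arrives at the alcohol level.

Step 5
Reactants: 10 (3aS,9bR)-8-(hydroxymethyl)-5-methyl-3a,4,5,9b-tetrahydronaphtho[2,1-b]furan-2(1H)-one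
Product: 13 (3aS,9bR)-8-(hydroxymethyl)-5-methyl-3a,4,5,6,9,9b-hexahydronaphtho[2,1-b]furan-2(1H)-one (alkenes C3=C8 and C1=C10 in germacrane numbering), via ring-opened lithium carboxylate 11 (not isolated), via dienyl hydroxy acid 12 (not isolated)
Conditions: LiOH (1.05 equiv), THF–H2O, rt, then evaporation to dryness; Li, NH3(l)–THF, −78 °C, then t-BuOH, −78 → −33 °C; NH4Cl; aq. HCl to pH 3, EtOAc, rt
Reagents that add atoms: none
Why: Birch reduction; the carboxylate is inert to dissolving metal and the benzylic alcohol, present as its lithium alkoxide before the proton source is added, resists hydrogenolysis; protonation at the two unsubstituted para carbons C2 and C9 leaves the alkenes at C3=C8 and C1=C10, and acidification re-closes the cis γ-hydroxy acid.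

Step 6
Reactants: 13 (3aS,9bR)-8-(hydroxymethyl)-5-methyl-3a,4,5,6,9,9b-hexahydronaphtho[2,1-b]furan-2(1H)-one
Product: 14 (1R,10R)-1,10-epoxide of 13 with free C14 hydroxyl
Conditions: Ti(OiPr)4 (10 mol%), D-(−)-diisopropyl tartrate (12 mol%), t-BuOOH, 4 Å MS, CH2Cl2, −20 °C
Reagents that add atoms: tert-butyl hydroperoxide, CC(C)(C)OO
Why: Katsuki–Sharpless asymmetric epoxidation; only the C1=C10 alkene is bound to titanium through the C14 hydroxyl, so the tetrasubstituted alkene is spared, and the D-tartrate delivers oxygen to the face that gives 10R (L-tartrates give 2S epoxy alcohols), fixing C10 by reagent control.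

Step 7
Reactants: 14 (1R,10R)-1,10-epoxide of 13
Product: 15 C14 tert-butyldiphenylsilyl ether of 14
Conditions: TBDPSCl, imidazole, DMF, 0 °C → rt
Reagents that add atoms: tert-butyl(chloro)diphenylsilane, CC(C)(C)[Si](Cl)(c1ccccc1)c1ccccc1
Why: Standard silylation of a primary alcohol; it marks O14 apart from O10 before either can meet a ketone, and the group survives the hydride, oxidation, ozonolysis, acid and base steps that follow.

Step 8
Reactants: 15 C14 tert-butyldiphenylsilyl ether of 14
Product: 16 (6S,10R)-triol: C3=C8 octalin with 6-OH and 7-(2-hydroxyethyl) cis to each other plus 10-OH and 10-CH2OTBDPS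
Conditions: LiEt3BH, THF, 0 °C → rt; aq. NH4Cl
Reagents that add atoms: none
Why: Hydride opening of a trisubstituted epoxide by LiEt3BH occurs by SN2 attack at the secondary carbon C1, so the C10–O bond and its configuration are kept and C1 becomes CH2; the lactone is reduced to the 1,4-diol in the same operation.

Step 9
Reactants: 16 (6S,10R)-triol
Product: 18 cis-fused octalin lactone with free tertiary 10-OH and 14-OTBDPS, via lactol 17 (not isolated)
Conditions: TEMPO (20 mol%), PhI(OAc)2, CH2Cl2, rt
Reagents that add atoms: none
Why: Oxoammonium-mediated oxidative lactonisation of a 1,4-diol: the primary alcohol is oxidised first, the aldehyde is captured by the C6 hydroxyl as lactol 17, and this is oxidised to the lactone; the tertiary alcohol, silyl ether and tetrasubstituted alkene are inert.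

Step 10
Reactants: 18 cis-fused octalin lactone with free 10-OH
Product: 19 octalin lactone with 10-OTMS and 14-OTBDPS
Conditions: N-(trimethylsilyl)imidazole, CH2Cl2, rt
Reagents that add atoms: 1-(trimethylsilyl)imidazole, C[Si](C)(C)n1ccnc1
Why: Neutral silylation of a tertiary alcohol; masking O10 keeps it from adding to the C3 ketone during the cleavage, so the next step yields a true diketone.

Step 11
Reactants: 19 octalin lactone with 10-OTMS and 14-OTBDPS
Product: 21 cyclodecane-3,8-dione lactone with 10-OTMS and 14-OTBDPS, via ozonide 20 (not isolated)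
Conditions: O3, CH2Cl2, −78 °C (Sudan Red 7B end-point); then Me2S, −78 °C → rt
Reagents that add atoms: ozone, [O-][O+]=O
Why: Ozone adds as a 1,3-dipole to the only C=C bond of 19, the electron-rich tetrasubstituted C3=C8 ring-fusion alkene; the primary ozonide fragments to a ketone and a carbonyl oxide held in the same molecule, which recombine to ozonide 20 (Criegee mechanism), and dimethyl sulfide then reduces the peroxide bond to release the C3 and C8 ketones. The closest known reaction is the ozonolysis of Birch-derived Δ9,10-octalins to cyclodecane-1,6-diones. No ring is closed: the ten-membered ring is already present as the perimeter of rings A and B and appears when their shared bond is cut, so no cyclisation mode or dilution is involved. No stereocenter is formed, and C6, C7 and C10 lie outside the reacting atoms. The only selectivity needed is chemoselectivity, which is secured because 19 has a single alkene and its lactone, silyl ethers and silicon-bound phenyl rings are inert to ozone at −78 °C when addition stops at the indicator end-point. The neutral reductive work-up avoids the transannular aldol reaction of the 1,6-diketone and enolisation at C7 next to the C8 ketone.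

Step 12
Reactants: 21 cyclodecane-3,8-dione lactone
Product: 23 (3S,10R)-3,10-epoxy-3-methoxy-8-ketone (bridged methyl ketal with 14-OTBDPS), via C3 hemiketal 22 (not isolated)
Conditions: PPTS (10 mol%), MeOH–CH2Cl2, 0 °C → rt
Reagents that add atoms: methanol, CO
Why: Acid methanolysis removes the tertiary trimethylsilyl ether; the freed O10 is 1,4 to C3 and adds transannularly to give hemiketal 22, which is converted through the bridged oxocarbenium ion into the mixed methyl ketal. O10 cannot reach C8, so the two carbonyls are differentiated, and C3 is fixed by C10 because the bridge spans one face only.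

Step 13
Reactants: 23 bridged methyl ketal 8-ketone
Product: 24 (8R)-alcohol of 23
Conditions: (S)-2-methyl-CBS-oxazaborolidine, BH3·SMe2, THF, −30 °C; MeOH
Reagents that add atoms: none
Why: Corey–Bakshi–Shibata reduction; with the α-branched C7 as the large and the C9 methylene as the small substituent, the (S)-catalyst should deliver hydride to give 8R, and the non-basic medium avoids β-elimination of the lactone carboxylate and epimerisation at C7.

Step 14
Reactants: 24 (8R)-alcohol; 25 (R)-2-methylbutanoic acid
Product: 26 8-O-[(R)-2-methylbutanoyl] ester of 24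
Conditions: EDC·HCl, DMAP, CH2Cl2, 0 °C → rt
Reagents that add atoms: none
Why: Steglich esterification; an α-alkyl acid without a heteroatom at the α-carbon is not prone to racemisation under carbodiimide–DMAP activation, and acylating at once removes the C8 hydroxyl that could otherwise translactonise onto C12.

Step 15
Reactants: 26 8-O-[(R)-2-methylbutanoyl] ester
Product: 29 α-methylene lactone with C3 methyl ketal and 14-OTBDPS, via Mannich base 27 (not isolated), via trimethylammonium iodide 28 (not isolated)
Conditions: LiHMDS (1.1 equiv), THF, −78 °C; CH2=NMe2+ I−, −78 → 0 °C; then MeI, MeOH, rt; then aq. NaHCO3, CH2Cl2, rt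
Reagents that add atoms: N,N-dimethylmethyleneiminium iodide (Eschenmoser's salt), C=[N+](C)C.[I-]
Why: Kinetic deprotonation takes the unhindered lactone α-methylene, which is more acidic than the α-branched acyclic ester; Mannich reaction with Eschenmoser's salt, quaternisation and base-induced elimination give the exo-methylene, and the ketal means no free hydroxyl or ketone is exposed to the base.

Step 16
Reactants: 29 α-methylene lactone methyl ketal
Product: 30 (3S)-hemiketal (4,5-dihydro target with 14-OTBDPS)
Conditions: 1 M aq. HCl, THF, 0 °C → rt
Reagents that add atoms: water, O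
Why: Acid hydrolysis of the mixed ketal through the same bridged oxocarbenium ion gives the hemiketal; the silyl ether, ester and methylene lactone tolerate dilute aqueous acid.

Step 17
Reactants: 30 (3S)-hemiketal
Product: 32 (4Z)-alkene hemiketal with 14-OTBDPS, via C4 phenylselenide 31 (not isolated)
Conditions: PhSeCl, EtOAc, rt; then 30% H2O2, pyridine, CH2Cl2, 0 °C → rt
Reagents that add atoms: none
Why: α-Selenenylation of a ketone through its enol followed by selenoxide syn-elimination: the HCl released opens 30 to the C3 ketone, whose more substituted enol (toward C4) is selenenylated; the selenoxide eliminates toward a ring hydrogen on C5, and inside the re-closed bridged hemiketal only the Z alkene fits the nine-membered oxacycle. Both C4 epimers converge here and the electron-poor methylene lactone reacts with neither reagent.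

Step 18
Reactants: 32 (4Z)-alkene hemiketal with 14-OTBDPS
Product: 33 CNP0328225.2
Conditions: HF·pyridine, pyridine, THF, 0 °C → rt
Reagents that add atoms: none
Why: Fluoride cleavage of the primary silyl ether under buffered, non-basic conditions leaves the methylene lactone, the ester and the allylic hemiketal intact.

## Compound list

1 | (3-bromophenyl)acetic acid | OC(=O)Cc1cccc(Br)c1 | starting material
2 | propene | CC=C | starting material
3 | (3-bromophenyl)acetyl chloride | ClC(=O)Cc1cccc(Br)c1 | intermediate
4 | 7-bromo-4-methyl-3,4-dihydronaphthalen-2(1H)-one (racemic) | CC1CC(=O)Cc2cc(Br)ccc12 | intermediate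
5 | ethyl bromoacetate | CCOC(=O)CBr | starting material
6 | 1-(7-bromo-4-methyl-3,4-dihydronaphthalen-2-yl)pyrrolidine | CC1CC(N2CCCC2)=Cc2cc(Br)ccc12 | intermediate
7 | ethyl 2-(7-bromo-4-methyl-2-oxo-1,2,3,4-tetrahydronaphthalen-1-yl)acetate (C1 labile, C4 racemic) | CCOC(=O)CC1C(=O)CC(C)c2ccc(Br)cc12 | intermediate
8 | ethyl 2-[(1R,2S)-7-bromo-2-hydroxy-4-methyl-1,2,3,4-tetrahydronaphthalen-1-yl]acetate (cis) | O[C@H]1CC(C)c2ccc(Br)cc2[C@H]1CC(=O)OCC | intermediate
9 | (3aS,9bR)-8-bromo-5-methyl-3a,4,5,9b-tetrahydronaphtho[2,1-b]furan-2(1H)-one (cis-fused) | C1C(=O)O[C@H]2CC(C)c3ccc(Br)cc3[C@@H]12 | intermediate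
10 | (3aS,9bR)-8-(hydroxymethyl)-5-methyl-3a,4,5,9b-tetrahydronaphtho[2,1-b]furan-2(1H)-one | C1C(=O)O[C@H]2CC(C)c3ccc(CO)cc3[C@@H]12 | intermediate
11 | lithium 2-[(1R,2S)-2-hydroxy-7-(hydroxymethyl)-4-methyl-1,2,3,4-tetrahydronaphthalen-1-yl]acetate | O[C@H]1CC(C)c2ccc(CO)cc2[C@H]1CC(=O)[O-].[Li+] | intermediate
12 | 2-[(1R,2S)-2-hydroxy-7-(hydroxymethyl)-4-methyl-1,2,3,4,5,8-hexahydronaphthalen-1-yl]acetic acid | O[C@H]1CC(C)C2=C(CC(CO)=CC2)[C@H]1CC(=O)O | intermediate
13 | (3aS,9bR)-8-(hydroxymethyl)-5-methyl-3a,4,5,6,9,9b-hexahydronaphtho[2,1-b]furan-2(1H)-one (cis-fused lactone; alkenes C3=C8 and C1=C10, germacrane numbering) | C1C(=O)O[C@H]2CC(C)C3=C(CC(CO)=CC3)[C@@H]12 | intermediate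
14 | (1R,10R)-1,10-epoxide of 13, free C14 hydroxyl, C3=C8 alkene retained | C1C(=O)O[C@H]2CC(C)C3=C(C[C@]4(CO)O[C@@H]4C3)[C@@H]12 | intermediate
15 | C14 tert-butyldiphenylsilyl ether of 14 | C1C(=O)O[C@H]2CC(C)C3=C(C[C@]4(CO[Si](c5ccccc5)(c5ccccc5)C(C)(C)C)O[C@@H]4C3)[C@@H]12 | intermediate
16 | (6S,10R)-triol: C3=C8 octalin with 6-OH, cis 7-(2-hydroxyethyl), 10-OH and 10-CH2OTBDPS | O[C@H]1CC(C)C2=C(C[C@@](O)(CO[Si](c3ccccc3)(c3ccccc3)C(C)(C)C)CC2)[C@H]1CCO | intermediate
17 | lactol (C12 hemiacetal) of 18 | C1C(O)O[C@H]2CC(C)C3=C(C[C@@](O)(CO[Si](c4ccccc4)(c4ccccc4)C(C)(C)C)CC3)[C@@H]12 | intermediate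
18 | cis-fused 6,12-lactone of the C3=C8 octalin with (10R)-10-OH and 14-OTBDPS | C1C(=O)O[C@H]2CC(C)C3=C(C[C@@](O)(CO[Si](c4ccccc4)(c4ccccc4)C(C)(C)C)CC3)[C@@H]12 | intermediate
19 | 10-O-trimethylsilyl ether of 18 (octalin lactone, precursor of the key step) | C1C(=O)O[C@H]2CC(C)C3=C(C[C@@](O[Si](C)(C)C)(CO[Si](c4ccccc4)(c4ccccc4)C(C)(C)C)CC3)[C@@H]12 | intermediate
20 | ozonide of 19 (1,2,4-trioxolane bridging C3 and C8) | C1C(=O)O[C@H]2CC(C)C3(OO4)CC[C@](O[Si](C)(C)C)(CO[Si](c5ccccc5)(c5ccccc5)C(C)(C)C)CC4(O3)[C@@H]12 | intermediate
21 | cyclodecane-3,8-dione with cis-fused 6,12-lactone, (10R)-10-OTMS and 14-OTBDPS | C1C(=O)O[C@H]2CC(C)C(=O)CC[C@](O[Si](C)(C)C)(CO[Si](c3ccccc3)(c3ccccc3)C(C)(C)C)CC(=O)[C@@H]12 | intermediate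
22 | (3S,10R)-3,10-epoxy-3-hydroxy-8-ketone (hemiketal), 14-OTBDPS | C1C(=O)O[C@H]2CC(C)[C@]3(O)CC[C@](CO[Si](c4ccccc4)(c4ccccc4)C(C)(C)C)(CC(=O)[C@@H]12)O3 | intermediate
23 | (3S,10R)-3,10-epoxy-3-methoxy-8-ketone (methyl ketal), 14-OTBDPS | C1C(=O)O[C@H]2CC(C)[C@]3(OC)CC[C@](CO[Si](c4ccccc4)(c4ccccc4)C(C)(C)C)(CC(=O)[C@@H]12)O3 | intermediate
24 | (8R)-alcohol of 23 (H-6, H-7, H-8 all cis) | C1C(=O)O[C@H]2CC(C)[C@]3(OC)CC[C@](CO[Si](c4ccccc4)(c4ccccc4)C(C)(C)C)(C[C@@H](O)[C@@H]12)O3 | intermediate
25 | (R)-2-methylbutanoic acid | CC[C@@H](C)C(=O)O | starting material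
26 | 8-O-[(R)-2-methylbutanoyl] ester of 24 | C1C(=O)O[C@H]2CC(C)[C@]3(OC)CC[C@](CO[Si](c4ccccc4)(c4ccccc4)C(C)(C)C)(C[C@@H](OC(=O)[C@H](C)CC)[C@@H]12)O3 | intermediate
27 | 11-(dimethylaminomethyl) lactone (Mannich base of 26, C11 epimers) | CN(C)CC1C(=O)O[C@H]2CC(C)[C@]3(OC)CC[C@](CO[Si](c4ccccc4)(c4ccccc4)C(C)(C)C)(C[C@@H](OC(=O)[C@H](C)CC)[C@@H]12)O3 | intermediate
28 | trimethylammonium iodide of 27 | C[N+](C)(C)CC1C(=O)O[C@H]2CC(C)[C@]3(OC)CC[C@](CO[Si](c4ccccc4)(c4ccccc4)C(C)(C)C)(C[C@@H](OC(=O)[C@H](C)CC)[C@@H]12)O3.[I-] | intermediate
29 | 11(13)-methylene lactone with C3 methyl ketal and 14-OTBDPS | C=C1C(=O)O[C@H]2CC(C)[C@]3(OC)CC[C@](CO[Si](c4ccccc4)(c4ccccc4)C(C)(C)C)(C[C@@H](OC(=O)[C@H](C)CC)[C@@H]12)O3 | intermediate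
30 | (3S)-hemiketal: 4,5-dihydro target as its 14-O-TBDPS ether | C=C1C(=O)O[C@H]2CC(C)[C@]3(O)CC[C@](CO[Si](c4ccccc4)(c4ccccc4)C(C)(C)C)(C[C@@H](OC(=O)[C@H](C)CC)[C@@H]12)O3 | intermediate
31 | 4-(phenylselanyl) derivative of 30 (C4 epimers) | C=C1C(=O)O[C@H]2CC(C)([Se]c4ccccc4)[C@]3(O)CC[C@](CO[Si](c4ccccc4)(c4ccccc4)C(C)(C)C)(C[C@@H](OC(=O)[C@H](C)CC)[C@@H]12)O3 | intermediate
32 | 14-O-tert-butyldiphenylsilyl ether of the target (4Z alkene, 3S hemiketal) | C=C1C(=O)O[C@H]2/C=C(/C)[C@]3(O)CC[C@](CO[Si](c4ccccc4)(c4ccccc4)C(C)(C)C)(C[C@@H](OC(=O)[C@H](C)CC)[C@@H]12)O3 | intermediate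
33 | CNP0328225.2 | C=C1C(=O)O[C@H]2/C=C(/C)[C@]3(O)CC[C@](CO)(C[C@@H](OC(=O)[C@H](C)CC)[C@@H]12)O3 | target

## Step count and least certain steps

Total step count: 18. Longest linear sequence: 18 steps (1 → 33); the route is linear, with 2, 5 and 25 entering as commercial reagents.

**Step 11 (key step).** The cleavage itself is dependable. What may go wrong lies in the product: transannular aldol closure of the 1,6-diketone to a hydroazulenone, enolisation at C7 with epimerisation or β-elimination of the lactone carboxylate, and slow reduction of the tetrasubstituted ozonide, which leaves peroxide that can rearrange. The fallback makes the same cut in two stages. From 19, osmylation (OsO4, pyridine, then aq. NaHSO3) should give the cis-3,8-diol F1, and glycol cleavage with Pb(OAc)4 and K2CO3 in benzene at 0 °C returns to 21 without a peroxidic intermediate.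

**Step 17.** Most likely to go wrong are enolisation toward C2 instead of C4 (selenium at the wrong carbon), elimination of the selenoxide toward the C15 methyl group (exocyclic alkene), and slow reaction because the keto tautomer of 30 is minor. The fallback changes the mechanism of both events. From 30, TMSOTf and Et3N in CH2Cl2 under equilibrating conditions should trap the open form as the 3,10-bis(trimethylsilyloxy) enol ether F2. Saegusa–Ito oxidation with Pd(OAc)2 (divalent palladium, stoichiometric) in MeCN gives the ring-opened 4-en-3-one F3 by β-hydride elimination, which favours the endocyclic enone. Dilute aqueous HCl removes the silyl group from O10, and the Z enone is drawn off as the hemiketal, returning to 32.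

**Step 13.** The risk is poor or reversed facial selectivity, because the conformational bias of the bridged ten-membered ring may override the catalyst; the two C4 epimers may also behave differently. The fallback uses the substrate's own bias. From 23, reduction with NaBH4 and CeCl3·7H2O in MeOH at −78 °C is taken to give the 8-epi alcohol F4. A Mitsunobu esterification with 25 (PPh3, diisopropyl azodicarboxylate, toluene) installs the ester with inversion and returns to 26, replacing steps 13 and 14.

**Step 5.** The risks are reduction of the lactone carbonyl if ring opening to the carboxylate is incomplete or the salt precipitates, hydrogenolysis of the benzylic C–O bond if the alkoxide is not fully formed, and base-induced conjugation of the 1,4-diene. The fallback masks the lactone as an acetal, so that no salt is needed and no lactone is present during the hydride steps.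
- From 10, i-Bu2AlH (CH2Cl2, −78 °C) gives lactol F5, and MeOH with PPTS gives the methyl lactol ether F6.
- Birch reduction of F6 as its lithium alkoxide gives the dienyl acetal F7.
- The chemistry of steps 6–8 is applied unchanged: epoxy alcohol F8, silyl ether F9, and hydride opening to the tertiary alcohol F10.
- Aqueous AcOH–THF hydrolyses the acetal to lactol 17, and the oxidation of step 9 returns to 18.

## Further compounds

F1 | step 11 | cis-3,8-diol of 19 (3,8-dihydroxy decalin lactone, 10-OTMS, 14-OTBDPS) | C1C(=O)O[C@H]2CC(C)C3(O)CC[C@](O[Si](C)(C)C)(CO[Si](c4ccccc4)(c4ccccc4)C(C)(C)C)CC3(O)[C@@H]12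
F2 | step 17 | ring-opened 3,10-bis(trimethylsilyloxy) 3-ene (silyl enol ether of the keto form of 30) | C=C1C(=O)O[C@H]2CC(C)=C(O[Si](C)(C)C)CC[C@](O[Si](C)(C)C)(CO[Si](c3ccccc3)(c3ccccc3)C(C)(C)C)C[C@@H](OC(=O)[C@H](C)CC)[C@@H]12
F3 | step 17 | ring-opened 4-en-3-one with 10-OTMS and 14-OTBDPS | C=C1C(=O)O[C@H]2C=C(C)C(=O)CC[C@](O[Si](C)(C)C)(CO[Si](c3ccccc3)(c3ccccc3)C(C)(C)C)C[C@@H](OC(=O)[C@H](C)CC)[C@@H]12
F4 | step 13 | 8-epi alcohol (8S) of 23 | C1C(=O)O[C@H]2CC(C)[C@]3(OC)CC[C@](CO[Si](c4ccccc4)(c4ccccc4)C(C)(C)C)(C[C@H](O)[C@@H]12)O3
F5 | step 5 | lactol from 10 | C1C(O)O[C@H]2CC(C)c3ccc(CO)cc3[C@@H]12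
F6 | step 5 | methyl lactol ether of 10 (2-methoxytetrahydrofuran, free benzylic alcohol) | C1C(OC)O[C@H]2CC(C)c3ccc(CO)cc3[C@@H]12
F7 | step 5 | Birch-reduced dienyl methyl acetal with allylic alcohol | C1C(OC)O[C@H]2CC(C)C3=C(CC(CO)=CC3)[C@@H]12
F8 | step 5 | (1R,10R)-epoxy alcohol methyl acetal | C1C(OC)O[C@H]2CC(C)C3=C(C[C@]4(CO)O[C@@H]4C3)[C@@H]12
F9 | step 5 | C14 tert-butyldiphenylsilyl ether of F8 | C1C(OC)O[C@H]2CC(C)C3=C(C[C@]4(CO[Si](c5ccccc5)(c5ccccc5)C(C)(C)C)O[C@@H]4C3)[C@@H]12
F10 | step 5 | (10R)-10-hydroxy methyl acetal with 14-OTBDPS | C1C(OC)O[C@H]2CC(C)C3=C(C[C@@](O)(CO[Si](c4ccccc4)(c4ccccc4)C(C)(C)C)CC3)[C@@H]12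
A1 | alternative 1 | methyl 3-[2-methoxy-4-methyl-7-(tert-butyldimethylsilyloxymethyl)-7-(2,2-dimethoxyethyl)-1,6-dioxaspiro[4.4]non-3-en-2-yl]propanoate | COC(=O)CC[C@@]1(OC)C=C(C)[C@]2(CC[C@](CO[Si](C)(C)C(C)(C)C)(CC(OC)OC)O2)O1
A2 | alternative 2 | C2-phenylsulfonyl 3,10-epoxy hemiketal with saturated lactone, C8 ester and 14-OTBS | C1C(=O)O[C@H]2/C=C(/C)[C@]3(O)[C@@H](S(=O)(=O)c4ccccc4)C[C@](CO[Si](C)(C)C(C)(C)C)(C[C@@H](OC(=O)[C@H](C)CC)[C@@H]12)O3
A3 | alternative 3 | 3,10-epoxy-3-methoxy ten-membered homoallylic alcohol (8-OH, 6-OTBS, 14-OTBS, C7 bearing 3-silyloxyprop-1-en-2-yl) | C=C(CO[Si](C)(C)C(C)(C)C)[C@H]1[C@@H](O[Si](C)(C)C(C)(C)C)/C=C(/C)[C@]2(OC)CC[C@](CO[Si](C)(C)C(C)(C)C)(C[C@H]1O)O2
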